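## Retrosynthetic overview

1. Numbering: C1 is the methyl on C2; C2=C3–C4=C5 is the diene; ring A is the oxane (O, C6, C8, C9, C10, C11; methyls C7, C12, C13; Br on C10); ring B is the cyclohexane (C14, C15, C16, C17, C19, C20; methyl C18 and OH on C17; Br on C19).
2. Last disconnection: the C3–C4 bond, made by carboalumination of a ring-B alkyne (C2≡C3) and coupling under Pd(PPh3)4 catalysis with a ring-A (E)-iodovinyl oxane; the C17 silyl ether is then removed.
3. Feature: ring B has the 1,4-pattern of an isoprene–acrolein adduct. C17–C19 is the former diene double bond (C18 the isoprene methyl) and C14 carries the former formyl carbon (C2), so an iminium-catalysed [4+2] cycloaddition forms C14–C20 and C15–C16 and sets C14.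
4. C14 relays to C17 and C19: both epoxides of the C17=C19 alkene hydrolyse to one trans-diaxial diol, and bromide displaces the C19 triflate with inversion (Br cis to C17–OH).
5. Ring A comes separately from (S)-linalool by 6-endo bromoetherification (O–C11 bond, Br on C10), then ozonolysis and Takai olefination; ring order: B (step 1), A (step 8), union (step 11).

Key step: step 1

Remarks (assumptions on the chemistry): the (5S)-imidazolidinone salt is taken to give the R adduct, as its benzyl-shielding model predicts (the 5R salt would be used otherwise). Commercial (S)-(+)-linalool is taken to be of high enantiomeric purity; any residue of its enantiomer would end as a separable diastereomer of 20.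

## Route

Step 1
Reactants: 1 2-methylbuta-1,3-diene (isoprene); 2 prop-2-enal (acrolein)
Product: 3 (1R)-4-methylcyclohex-3-ene-1-carbaldehyde
Conditions: (5S)-5-benzyl-2,2,3-trimethylimidazolidin-4-one hydrochloride (20 mol%), isoprene in threefold excess, MeNO2/H2O 95:5, 23 °C
Reagents that add atoms: none
Why: The amine salt condenses with 2 to the (E)-iminium ion, whose lowered LUMO undergoes a concerted, asynchronous [4+2] cycloaddition with s-cis 1, and hydrolysis of the product iminium ion releases 3 and the catalyst; the closest known reaction type is the iminium-catalysed enantioselective Diels–Alder reaction of enals with acyclic dienes, of which this pair is a standard case. Ring B closes by an intermolecular cycloaddition in which both sigma bonds (C14–C20 and C15–C16) form suprafacially on each partner. The only new stereocentre, C14, is set by the catalyst: the geminal methyl groups fix the iminium geometry and the benzyl group covers one face of the iminium alkene, so the diene adds to the open face and gives the R configuration. The step needs enantiofacial selectivity, secured by that shielding, and para regioselectivity, secured by the 2-methyl group of the diene, which puts the larger HOMO coefficient on the isoprene terminus that bonds to the beta carbon of the iminium ion. Any minor enantiomer should be removable by crystallisation of diol 7 or, after coupling with 18, as a diastereomer.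

Step 2
Reactants: 3 (1R)-4-methylcyclohex-3-ene-1-carbaldehyde
Product: 4 (4R)-4-(2,2-dibromoethenyl)-1-methylcyclohex-1-ene
Conditions: CBr4 (2 equiv), PPh3 (2 equiv), Zn (2 equiv), CH2Cl2, rt; then 3, 0 °C → rt
Reagents that add atoms: carbon tetrabromide, BrC(Br)(Br)Br
Why: Ramirez dibromo-olefination (first stage of the Corey–Fuchs sequence): the neutral ylide Ph3P=CBr2, generated with Zn so that no acidic phosphonium bromide is present, converts the aldehyde in a Wittig reaction without epimerising the adjacent C14 stereocentre or touching the ring alkene.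

Step 3
Reactants: 4 (4R)-4-(2,2-dibromoethenyl)-1-methylcyclohex-1-ene
Product: 7 (1S,2S,4R)-4-(2,2-dibromoethenyl)-1-methylcyclohexane-1,2-diol, via (1R,4R,6S)-epoxide 5 (not isolated), via (1S,4R,6R)-epoxide 6 (not isolated)
Conditions: mCPBA, NaHCO3, CH2Cl2, 0 °C; aqueous Na2SO3/NaHCO3 wash; then HClO4 (3 mol%), THF/H2O 3:1, 0 °C → rt
Reagents that add atoms: 3-chloroperoxybenzoic acid (mCPBA), OOC(=O)c1cccc(Cl)c1; water, O
Why: Prilezhaev epoxidation takes place only at the electron-rich ring alkene (the dibromoalkene is deactivated) and gives both epoxides, which acid-catalysed hydrolysis should open trans-diaxially on the half-chair that keeps the dibromoethenyl group equatorial (Fürst–Plattner rule), water entering with inversion at C17 of 5 and at C19 of 6, so that both converge on the diol with C17–OH cis and C19–OH trans to the C14 substituent, as is known for the two limonene 1,2-oxides.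

Step 4
Reactants: 7 (1S,2S,4R)-4-(2,2-dibromoethenyl)-1-methylcyclohexane-1,2-diol
Product: 8 (1S,2S,4R)-4-(2,2-dibromoethenyl)-1-methyl-1,2-bis[(triethylsilyl)oxy]cyclohexane
Conditions: TESOTf (2.6 equiv), 2,6-lutidine (4 equiv), CH2Cl2, −78 → 0 °C
Reagents that add atoms: triethylsilyl trifluoromethanesulfonate, CC[Si](CC)(CC)OS(=O)(=O)C(F)(F)F
Why: A silyl triflate with a hindered pyridine base silylates both the axial secondary and the tertiary hydroxyl group, which removes the acidic protons before the organolithium step and installs the tertiary ether that is kept until the end.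

Step 5
Reactants: 8 (1S,2S,4R)-4-(2,2-dibromoethenyl)-1-methyl-1,2-bis[(triethylsilyl)oxy]cyclohexane
Product: 10 (1S,2S,4R)-4-ethynyl-1-methyl-1,2-bis[(triethylsilyl)oxy]cyclohexane, via lithium acetylide 9 (not isolated)
Conditions: n-BuLi (2.2 equiv), THF, −78 °C; then H2O
Reagents that add atoms: none
Why: Second stage of the Corey–Fuchs sequence: bromine–lithium exchange, alpha-elimination with 1,2-hydrogen shift (Fritsch–Buttenberg–Wiechell rearrangement) and deprotonation give the lithium acetylide 9, which water protonates, and no stereocentre is involved.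

Step 6
Reactants: 10 (1S,2S,4R)-4-ethynyl-1-methyl-1,2-bis[(triethylsilyl)oxy]cyclohexane
Product: 11 (1S,2S,5R)-5-ethynyl-2-methyl-2-[(triethylsilyl)oxy]cyclohexan-1-ol
Conditions: pyridinium p-toluenesulfonate (0.2 equiv), MeOH/CH2Cl2 1:1, 0 °C
Reagents that add atoms: none
Why: Acid-catalysed methanolysis should remove the less hindered secondary triethylsilyl ether much faster than the tertiary one, so that only the C19 hydroxyl is set free.

Step 7
Reactants: 11 (1S,2S,5R)-5-ethynyl-2-methyl-2-[(triethylsilyl)oxy]cyclohexan-1-ol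
Product: 13 {[(1S,2R,4R)-2-bromo-4-ethynyl-1-methylcyclohexyl]oxy}triethylsilane, via secondary triflate 12 (not isolated)
Conditions: Tf2O (1.3 equiv), pyridine (3 equiv), CH2Cl2, −30 → 0 °C; then n-Bu4NBr (4 equiv), 0 °C → rt
Reagents that add atoms: tetrabutylammonium bromide, CCCC[N+](CCCC)(CCCC)CCCC.[Br-]
Why: The axial secondary alcohol is converted into its triflate and displaced by bromide in an SN2 reaction with inversion at C19, which should give the equatorial bromide cis to the C17 oxygen, while the triethylsilyl group keeps the antiperiplanar tertiary oxygen from closing an epoxide and the weakly basic bromide limits elimination.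

Step 8
Reactants: 14 (3S)-3,7-dimethylocta-1,6-dien-3-ol ((S)-(+)-linalool)
Product: 15 (3R,6S)-3-bromo-6-ethenyl-2,2,6-trimethyloxane
Conditions: 2,4,4,6-tetrabromocyclohexa-2,5-dien-1-one (TBCO, 1.1 equiv), MeNO2, 0 °C → rt, dark; chromatography
Reagents that add atoms: 2,4,4,6-tetrabromocyclohexa-2,5-dien-1-one, O=C1C(Br)=CC(Br)(Br)C=C1Br
Why: Electrophilic bromoetherification: the bromonium ion of the electron-rich trisubstituted alkene is opened anti at its tertiary carbon C11 by the tertiary hydroxyl through a chair transition state (6-endo, Markovnikov) that places bromine equatorial, the linalool stereocentre C6 is untouched, and C10 should form in both configurations because methyl and vinyl on C6 are of similar size, so the (3R,6S)-epimer (bromine trans to vinyl) has to be separated by chromatography from its C10 epimer and from 5-exo oxolane by-products.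

Step 9
Reactants: 15 (3R,6S)-3-bromo-6-ethenyl-2,2,6-trimethyloxane
Product: 17 (2S,5R)-5-bromo-2,6,6-trimethyloxane-2-carbaldehyde, via ozonide 16 (not isolated)
Conditions: O3, CH2Cl2, −78 °C; then PPh3, −78 °C → rt
Reagents that add atoms: ozone, [O-][O+]=O
Why: Ozonolysis with reductive work-up cleaves the only alkene to the aldehyde, whose alpha-carbon is fully substituted and cannot epimerise, and the secondary bromide and the ether are inert to ozone.

Step 10
Reactants: 17 (2S,5R)-5-bromo-2,6,6-trimethyloxane-2-carbaldehyde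
Product: 18 (3R,6S)-3-bromo-6-[(E)-2-iodoethenyl]-2,2,6-trimethyloxane
Conditions: CrCl2 (6 equiv), CHI3 (2 equiv), THF, 0 °C → rt
Reagents that add atoms: iodoform, IC(I)I
Why: Takai olefination: the geminal dichromium species formed from CHI3 and CrCl2 adds to the aldehyde and eliminates anti, which with the bulky quaternary neighbour should give the (E)-vinyl iodide, and the non-basic divalent chromium reagent leaves the secondary bromide and the ether untouched.

Step 11
Reactants: 13 {[(1S,2R,4R)-2-bromo-4-ethynyl-1-methylcyclohexyl]oxy}triethylsilane; 18 (3R,6S)-3-bromo-6-[(E)-2-iodoethenyl]-2,2,6-trimethyloxane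
Product: 20 {[(1S,2R,4R)-2-bromo-4-{(2E,4E)-5-[(2S,5R)-5-bromo-2,6,6-trimethyloxan-2-yl]penta-2,4-dien-2-yl}-1-methylcyclohexyl]oxy}triethylsilane, via alkenylalane 19 (not isolated)
Conditions: Me3Al (2.5 equiv), Cp2ZrCl2 (0.25 equiv), CH2Cl2, rt; volatiles removed; then 18, Pd(PPh3)4 (5 mol%), ZnCl2 (0.2 equiv), THF, rt
Reagents that add atoms: trimethylaluminium, C[Al](C)C
Why: Zirconium-catalysed syn-carboalumination (Negishi carboalumination) adds methyl to the internal and aluminium to the terminal alkyne carbon to give the (E)-alkenylalane 19, which couples under zinc-assisted, zerovalent-palladium catalysis (Negishi coupling) with vinyl iodide 18 with retention of both alkene geometries, oxidative addition into the alkenyl carbon–iodine bond being far faster than into the secondary alkyl bromides.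

Step 12
Reactants: 20 {[(1S,2R,4R)-2-bromo-4-{(2E,4E)-5-[(2S,5R)-5-bromo-2,6,6-trimethyloxan-2-yl]penta-2,4-dien-2-yl}-1-methylcyclohexyl]oxy}triethylsilane
Product: 21 (1S,2R,4R)-2-bromo-4-{(2E,4E)-5-[(2S,5R)-5-bromo-2,6,6-trimethyloxan-2-yl]penta-2,4-dien-2-yl}-1-methylcyclohexan-1-ol (CNP0199463.1)
Conditions: HF·pyridine, pyridine, THF, 0 °C → rt
Reagents that add atoms: none
Why: Fluoride cleaves the silicon–oxygen bond of the tertiary triethylsilyl ether under pyridine-buffered conditions that should avoid ionisation of the tertiary allylic ether at C6, and the liberated cis-bromohydrin cannot close to an epoxide because oxygen and bromine are not antiperiplanar.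

## Compound list

1 | 2-methylbuta-1,3-diene (isoprene) | C=CC(C)=C | starting material
2 | prop-2-enal (acrolein) | C=CC=O | starting material
3 | (1R)-4-methylcyclohex-3-ene-1-carbaldehyde | O=C[C@@H]1CCC(C)=CC1 | intermediate
4 | (4R)-4-(2,2-dibromoethenyl)-1-methylcyclohex-1-ene | BrC(Br)=C[C@@H]1CCC(C)=CC1 | intermediate
5 | (1R,4R,6S)-4-(2,2-dibromoethenyl)-1-methyl-7-oxabicyclo[4.1.0]heptane (epoxide oxygen anti to the dibromoethenyl group) | BrC(Br)=C[C@@H]1CC[C@@]2(C)O[C@H]2C1 | intermediate (not isolated)
6 | (1S,4R,6R)-4-(2,2-dibromoethenyl)-1-methyl-7-oxabicyclo[4.1.0]heptane (epoxide oxygen syn to the dibromoethenyl group) | BrC(Br)=C[C@@H]1CC[C@]2(C)O[C@@H]2C1 | intermediate (not isolated)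
7 | (1S,2S,4R)-4-(2,2-dibromoethenyl)-1-methylcyclohexane-1,2-diol | BrC(Br)=C[C@@H]1CC[C@](C)(O)[C@@H](O)C1 | intermediate
8 | (1S,2S,4R)-4-(2,2-dibromoethenyl)-1-methyl-1,2-bis[(triethylsilyl)oxy]cyclohexane | BrC(Br)=C[C@@H]1CC[C@](C)(O[Si](CC)(CC)CC)[C@@H](O[Si](CC)(CC)CC)C1 | intermediate
9 | lithium acetylide of 10 (lithium in place of the alkyne hydrogen) | [Li]C#C[C@@H]1CC[C@](C)(O[Si](CC)(CC)CC)[C@@H](O[Si](CC)(CC)CC)C1 | intermediate (not isolated)
10 | (1S,2S,4R)-4-ethynyl-1-methyl-1,2-bis[(triethylsilyl)oxy]cyclohexane | C#C[C@@H]1CC[C@](C)(O[Si](CC)(CC)CC)[C@@H](O[Si](CC)(CC)CC)C1 | intermediate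
11 | (1S,2S,5R)-5-ethynyl-2-methyl-2-[(triethylsilyl)oxy]cyclohexan-1-ol | C#C[C@@H]1CC[C@](C)(O[Si](CC)(CC)CC)[C@@H](O)C1 | intermediate
12 | (1S,2S,5R)-5-ethynyl-2-methyl-2-[(triethylsilyl)oxy]cyclohexyl trifluoromethanesulfonate | C#C[C@@H]1CC[C@](C)(O[Si](CC)(CC)CC)[C@@H](OS(=O)(=O)C(F)(F)F)C1 | intermediate (not isolated)
13 | {[(1S,2R,4R)-2-bromo-4-ethynyl-1-methylcyclohexyl]oxy}triethylsilane | C#C[C@@H]1CC[C@](C)(O[Si](CC)(CC)CC)[C@H](Br)C1 | intermediate
14 | (3S)-3,7-dimethylocta-1,6-dien-3-ol ((S)-(+)-linalool) | C=C[C@@](C)(O)CCC=C(C)C | starting material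
15 | (3R,6S)-3-bromo-6-ethenyl-2,2,6-trimethyloxane | C=C[C@]1(C)CC[C@@H](Br)C(C)(C)O1 | intermediate
16 | (3R,6S)-3-bromo-2,2,6-trimethyl-6-(1,2,4-trioxolan-3-yl)oxane (either configuration at the trioxolane carbon) | C1OC(OO1)[C@]2(C)CC[C@@H](Br)C(C)(C)O2 | intermediate (not isolated)
17 | (2S,5R)-5-bromo-2,6,6-trimethyloxane-2-carbaldehyde | O=C[C@]1(C)CC[C@@H](Br)C(C)(C)O1 | intermediate
18 | (3R,6S)-3-bromo-6-[(E)-2-iodoethenyl]-2,2,6-trimethyloxane | I/C=C/[C@]1(C)CC[C@@H](Br)C(C)(C)O1 | intermediate
19 | {(E)-2-[(1R,3R,4S)-3-bromo-4-methyl-4-[(triethylsilyl)oxy]cyclohexyl]prop-1-en-1-yl}dimethylalumane | C/C(=C\[Al](C)C)[C@@H]1CC[C@](C)(O[Si](CC)(CC)CC)[C@H](Br)C1 | intermediate (not isolated)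
20 | {[(1S,2R,4R)-2-bromo-4-{(2E,4E)-5-[(2S,5R)-5-bromo-2,6,6-trimethyloxan-2-yl]penta-2,4-dien-2-yl}-1-methylcyclohexyl]oxy}triethylsilane | C/C(=C\C=C\[C@]1(C)CC[C@@H](Br)C(C)(C)O1)[C@@H]1CC[C@](C)(O[Si](CC)(CC)CC)[C@H](Br)C1 | intermediate
21 | (1S,2R,4R)-2-bromo-4-{(2E,4E)-5-[(2S,5R)-5-bromo-2,6,6-trimethyloxan-2-yl]penta-2,4-dien-2-yl}-1-methylcyclohexan-1-ol | C/C(=C\C=C\[C@]1(C)CC[C@@H](Br)C(C)(C)O1)[C@@H]1CC[C@](C)(O)[C@H](Br)C1 | target

## Step count

Total: 12 steps. Longest linear sequence: 9 steps (steps 1–7, 11, 12, from isoprene and acrolein); the linalool branch is steps 8–10.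

## Steps most likely to fail

**Step 7.** Backside attack of bromide on the axial C19 triflate is slowed by the fully substituted C17 and by the antiperiplanar axial silyloxy group. Elimination towards C20 and participation of the C17 oxygen (epoxide formation or substitution with retention) may therefore outrun inversion.

Fallback, from 10 back to 13: both silyl ethers of 10 are removed with Bu4NF in THF to give (1S,2S,4R)-4-ethynyl-1-methylcyclohexane-1,2-diol F1. SOCl2 and Et3N in CH2Cl2 at 0 °C should close the trans-fused (1S,2S,4R)-4-ethynyl-1-methylcyclohexane-1,2-diyl sulfite F2 on the ring-flipped chair (both oxygens equatorial, the slim ethynyl group and the methyl axial). Brief oxidation with NaIO4 and catalytic RuCl3 in MeCN/H2O at 0 °C, kept short to spare the alkyne, should give (1S,2S,4R)-4-ethynyl-1-methylcyclohexane-1,2-diyl sulfate F3. LiBr in THF should open the cyclic sulfate at the secondary carbon C19 with inversion to lithium (1S,2R,4R)-2-bromo-4-ethynyl-1-methylcyclohexyl sulfate F4; here one group both activates C19 and masks the C17 oxygen as a non-participating ester. Catalytic H2SO4 and water in THF hydrolyse it to (1S,2R,4R)-2-bromo-4-ethynyl-1-methylcyclohexan-1-ol F5, and TESOTf with 2,6-lutidine returns to 13.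

**Step 8.** 5-exo closure to oxolanes competes with the 6-endo mode, and there is no facial control at C10, so recovery of the needed epimer may be low.

Fallback, from 14 back to 15: Hg(OCOCF3)2 in MeNO2 at 0 °C should cyclise linalool in the strictly Markovnikov sense (oxygen to C11, mercury to C10, anti addition) to [(3R,6S)-6-ethenyl-2,2,6-trimethyloxan-3-yl]mercury trifluoroacetate F6. Aqueous KBr converts it into bromo[(3R,6S)-6-ethenyl-2,2,6-trimethyloxan-3-yl]mercury F7, at which stage the C10 epimers are separated by crystallisation or chromatography. Polar brominolysis (Br2, LiBr, pyridine, under O2 to suppress radical chains, 0 °C) should replace mercury by bromine with retention and give 15. This secures ring size but not the C10 configuration.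

**Step 11.** In the coupling stage, methyl transfer from residual methylaluminium species, slow transmetalation of the crowded alkenylalane, and Lewis-acid-induced ionisation of the tertiary allylic ether at C6 may erode the yield.

Fallback, from 13 (through alane 19) and from 17, back to 20: alane 19 is quenched with I2 in THF at −30 °C to give {[(1S,2R,4R)-2-bromo-4-[(E)-1-iodoprop-1-en-2-yl]-1-methylcyclohexyl]oxy}triethylsilane F8. Aldehyde 17 is converted by Takai–Utimoto boryl-olefination (CrCl2, LiI, 2-(dichloromethyl)-4,4,5,5-tetramethyl-1,3,2-dioxaborolane, THF, rt) into 2-[(E)-2-[(2S,5R)-5-bromo-2,6,6-trimethyloxan-2-yl]ethenyl]-4,4,5,5-tetramethyl-1,3,2-dioxaborolane F9. Suzuki–Miyaura coupling of F8 with F9 (PdCl2(dppf), K3PO4, THF/H2O, rt) should form the C3–C4 bond with retention of both geometries and give 20, with no aluminium or zinc Lewis acid in the coupling flask.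

## Further compounds

F1 | step 7 | (1S,2S,4R)-4-ethynyl-1-methylcyclohexane-1,2-diol | C#C[C@@H]1CC[C@](C)(O)[C@@H](O)C1
F2 | step 7 | (1S,2S,4R)-4-ethynyl-1-methylcyclohexane-1,2-diyl sulfite (trans-fused cyclic sulfite, either configuration at sulfur) | C#C[C@@H]1CC[C@]2(C)OS(=O)O[C@H]2C1
F3 | step 7 | (1S,2S,4R)-4-ethynyl-1-methylcyclohexane-1,2-diyl sulfate (trans-fused cyclic sulfate) | C#C[C@@H]1CC[C@]2(C)OS(=O)(=O)O[C@H]2C1
F4 | step 7 | lithium (1S,2R,4R)-2-bromo-4-ethynyl-1-methylcyclohexyl sulfate | C#C[C@@H]1CC[C@](C)(OS(=O)(=O)[O-])[C@H](Br)C1.[Li+]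
F5 | step 7 | (1S,2R,4R)-2-bromo-4-ethynyl-1-methylcyclohexan-1-ol | C#C[C@@H]1CC[C@](C)(O)[C@H](Br)C1
F6 | step 8 | [(3R,6S)-6-ethenyl-2,2,6-trimethyloxan-3-yl]mercury trifluoroacetate | C=C[C@]1(C)CC[C@@H]([Hg]OC(=O)C(F)(F)F)C(C)(C)O1
F7 | step 8 | bromo[(3R,6S)-6-ethenyl-2,2,6-trimethyloxan-3-yl]mercury | C=C[C@]1(C)CC[C@@H]([Hg]Br)C(C)(C)O1
F8 | step 11 | {[(1S,2R,4R)-2-bromo-4-[(E)-1-iodoprop-1-en-2-yl]-1-methylcyclohexyl]oxy}triethylsilane | C/C(=C\I)[C@@H]1CC[C@](C)(O[Si](CC)(CC)CC)[C@H](Br)C1
F9 | step 11 | 2-[(E)-2-[(2S,5R)-5-bromo-2,6,6-trimethyloxan-2-yl]ethenyl]-4,4,5,5-tetramethyl-1,3,2-dioxaborolane | CC1(C)OB(/C=C/[C@]2(C)CC[C@@H](Br)C(C)(C)O2)OC1(C)C
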